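## Compound numbering used throughout

1 tetradecanoyl chloride; 2 N-methoxy-N-methyltetradecanamide; 3 2,2,6-trimethyl-4H-1,3-dioxin-4-one; 4 acetyl chloride; 5 keto-dioxinone; 6 diketo-dioxinone (precursor of the key step); 7 cyclic aldol (not isolated); 8 resorcylate acetonide (product of the key step); 9 its benzyl ether; 10 ring-opened N-methoxy-N-methylamide; 11 hydroxy ketone; 12 methoxy ketone; 13 benzyl-protected aryl acetate; 14 ardisiphenol D.

Ring numbering of the target: C1 carries the tridecyl chain, C2 is CH, C3 carries OH, C4 is CH, C5 carries OMe, C6 carries OAc.

## Analysis of the target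

Ardisiphenol D (14) is a 1,2,3,5-tetrasubstituted benzene without any stereocentre. Three adjacent ring carbons, C5, C6 and C1, carry methoxy, acetoxy and an unbranched C13 chain, and the only free hydroxyl (C3) lies para to the acetoxy group. The compound is therefore a hydroquinone monoacetate in which the crowded oxygen (C6, between OMe and the chain) is acylated and the exposed oxygen (C3) is free, the reverse of what direct acylation of the parent hydroquinone would favour. The aryl acetate is the sensitive group: bases and nucleophilic solvents cleave or transfer it, and the deacetylated hydroquinone would oxidise readily to the quinone. The difficulty lies in placing three different oxygen substituents on a ring with only two hydrogens and keeping them distinguishable until the acetate is in place. The strategy rests on the fact that C1 (alkyl), C3 (O) and C5 (O), with C2 and C4 unsubstituted, form a 5-alkylresorcinol pattern, the pattern of a folded polyketide chain. In such a chain C6 is the carbon that bears the chain carboxyl, so C6 can be marked by carbon and later exchanged for oxygen, with the carboxyl carbon ending up as the acetate carbonyl.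

## Retrosynthetic reasoning

The free C3 hydroxyl of 14 is traced back to the benzyl ether 13. Benzyl is removed last by neutral hydrogenolysis, which the aryl acetate tolerates, so no basic or nucleophilic step follows the introduction of the acetate.

The C6–O bond of 13 is traced back to a C6–C bond in methyl ketone 12. A Baeyer–Villiger oxidation inserts oxygen between C6 and the acetyl carbon, so the acetate of the target is formed from carbon already on the ring and no separate acetylation of a hindered phenol is needed. The forward reaction needs migration of the electron-rich aryl group and not of methyl, which the ortho and para oxygen donors of 12 favour.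

The methyl ether of 12 is cut to the phenol 11, and the methyl ketone of 11 to the N-methoxy-N-methylamide 10, which accepts exactly one methyl nucleophile. Amide 10 is the ring-opened form of the benzodioxinone 9. In 9 the carboxyl and the C5 oxygen are joined in one acetonide-type ring, so opening that ring at the carbonyl sets free only the C5 phenol, which is the one to be methylated.

Benzyl ether 9 comes from phenol 8 by alkylation of its single free hydroxyl. In 8 the C3 oxygen is free and the C5 oxygen is masked, so the two resorcinol oxygens are differentiated by construction and no selective protection has to be found.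

The benzene ring of 8 is opened at C1–C6, which leads to the open-chain diketo-dioxinone 6. This is the central disconnection. It is made here because the chain needs no regiochemical control: each ring carbon is one defined chain carbon. In the forward direction the dioxinone α-carbon (C6) must add to the tridecyl ketone carbon (C1) to give aldol 7, which aromatises by dehydration and enolisation. The dioxinone keeps the carboxyl and the C5 carbonyl masked until that moment and then remains as the protecting ring of 8.

Compound 6 is cut between the chain carbons that become C1 and C2 of the arene, giving the keto-dioxinone 5 as a dianion and the acyl donor 2. Amide 2 is preferred to the acid chloride 1 as the electrophile because its tetrahedral adduct persists until work-up, so the acidic 1,3-diketone of 6 never meets unreacted dianion.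

Keto-dioxinone 5 is cut between the carbons that become C3 and C4, giving the dienolate of dioxinone 3 and acetyl chloride 4. Amide 2 is made in one step from acid chloride 1. All three carbon sources (1, 3, 4) are commercial.

## Alternatives that were turned down

Alternative 1: The ring is kept intact and two substituents are added across an aryne, cutting the C1–chain bond and the C6–O bond together. The product of the key step would be 2-methoxy-6-tridecyl-4-(triisopropylsilyloxy)phenol A1. To reach A1, the fluoroarene 1-fluoro-3-methoxy-5-(triisopropylsilyloxy)benzene A2 would be lithiated at the carbon between F and OMe and would lose fluoride to give the aryne. Tridecyllithium A3 would add at C1, the position remote from OMe, and the resulting C6 aryllithium would be trapped with a borate ester and oxidised to the phenol. Acetylation of A1 and removal of the silyl group would finish the synthesis.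
- For it: it is by far the shortest plan, about four to five operations, and it forms the C–C and the C–O bond of A1 in one flask. The direction of addition to a 3-alkoxyaryne is well founded. On step economy it is clearly stronger than the chosen route.
- Against it: all three ring hydrogens of A2 lie between two heteroatom substituents. Lithiation on the other side of fluorine would give the isomeric aryne and a regioisomer of A1. A3 has to act as base and as nucleophile, and the aryllithium intermediates can add to the aryne themselves. The last step removes the silyl group of acetylated A1 with fluoride beside a base-labile aryl acetate.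
- Comparison: the chosen route is longer, but its regiochemistry follows from chain connectivity and not from competing rates. Its ring-forming step runs at room temperature without organolithium cascades, and its last step is neutral.

Alternative 2: Two ring bonds, C1–C2 and C5–C6, are cut in a Diels–Alder sense. The product of the key step would be 1-[4-(tert-butyldimethylsilyloxy)-2-methoxy-6-tridecylphenyl]ethanone A4. Heating the diene 1-methoxy-3-(tert-butyldimethylsilyloxy)cyclohexa-1,3-diene A5 with heptadec-3-yn-2-one A6 would give a bicyclo[2.2.2]octadiene. Cycloreversion with loss of the two-carbon bridge (Alder–Rickert) would then give A4. Baeyer–Villiger oxidation of A4 and desilylation would follow.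
- For it: it is convergent and short, about six steps. The donor pattern of A5 and the acceptor A6 match, so the regiochemistry should be right. A4 already carries the acetyl group at C6 and the methyl ether at C5, so the chain assembly, the aromatisation and the conversion of carboxyl into acetyl of the chosen route (steps 2 to 8) have no counterpart. It is stronger on convergence and step count.
- Against it: A6 is an internal ynone with an alkyl group on its β-carbon and is a poor dienophile. The C5–C6 bond joins two fully substituted carbons. The temperatures needed for cycloaddition and extrusion put the silyl enol ether of A5 at risk of isomerisation and hydrolysis. The Baeyer–Villiger step on a di-ortho-substituted ketone is not avoided, and the silyl group must again be removed next to the aryl acetate.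
- Comparison: the chosen route forms its ring under mild conditions from a substrate made for that closure, and uses a benzyl group that is removed without base or fluoride.

Alternative 3: The ring is cut at C2–C3 and derived from a four-membered ring. The product of the key step would be 2-methoxy-6-tridecylbenzene-1,4-diol A7. Thermolysis of 4-hydroxy-3-methoxy-4-(pentadec-1-en-2-yl)cyclobut-2-en-1-one A8 would open it to a dienylketene, and 6π electrocyclisation with tautomerisation would give A7.
- For it: the substitution pattern is fixed completely by the cyclobutenone A8, and the thermolysis is neutral. The C6 oxygen arrives as oxygen, so no Baeyer–Villiger step is needed. On that point it is stronger than the chosen route.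
- Against it: A7 is a free, air-sensitive hydroquinone in which the hindered C6 hydroxyl must be acetylated while the exposed C3 hydroxyl stays free. That requires protection, acetylation and deprotection. A8 needs a monoalkoxy cyclobutenedione with a ring hydrogen and a 2-metallated long-chain 1-alkene, each several steps from commercial materials. The total is no shorter than the chosen route.
- Comparison: in the chosen route the two oxygens never compete, because one is a phenol and the other is still a carboxyl carbon when they are told apart.

Key step: step 4

## Route

Assumption: 6 is drawn as its triketo tautomer although it should exist mainly in enolised forms; the reasoning is unaffected.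

Step 1
Reactants: 1 tetradecanoyl chloride
Product: 2 N-methoxy-N-methyltetradecanamide
Conditions: MeNHOMe·HCl, Et3N, CH2Cl2, 0 °C → rt
Reagents that add atoms: N,O-dimethylhydroxylamine hydrochloride, CNOC.Cl
Why: N-acylation of the hydroxylamine by the acid chloride (Weinreb amide formation). The amide is made because its chelated tetrahedral adduct in step 3 does not release a ketone before work-up.

Step 2
Reactants: 3 2,2,6-trimethyl-4H-1,3-dioxin-4-one; 4 acetyl chloride
Product: 5 2,2-dimethyl-6-(2-oxopropyl)-4H-1,3-dioxin-4-one
Conditions: LiN(SiMe3)2, THF, −78 °C; then 4 (0.5 equiv), −78 °C; aq. NH4Cl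
Reagents that add atoms: none
Why: LiN(SiMe3)2 deprotonates the C6 methyl group of 3 to the lithium dienolate, which is C-acylated at that carbon by 4 (crossed Claisen-type acylation). The dienolate is used in twofold excess because 5 is more acidic than 3 and consumes a second equivalent; unreacted 3 can be recovered.

Step 3
Reactants: 5 2,2-dimethyl-6-(2-oxopropyl)-4H-1,3-dioxin-4-one; 2 N-methoxy-N-methyltetradecanamide
Product: 6 2,2-dimethyl-6-(2,4-dioxoheptadecyl)-4H-1,3-dioxin-4-one
Conditions: LiN(iPr)2 (2.1 equiv), THF, −78 °C; then 2, −78 → −20 °C; aq. NH4Cl
Reagents that add atoms: none
Why: Two equivalents of LiN(iPr)2 form the dianion of 5, first at the doubly activated ring-side methylene and then at the terminal methyl, and the dianion reacts at its terminal carbon with the Weinreb amide (dianion Claisen-type acylation). The chelated tetrahedral adduct holds until the quench, so the 1,3-diketone of 6 is not exposed to dianion and no second acylation should occur.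

Step 4
Reactants: 6 2,2-dimethyl-6-(2,4-dioxoheptadecyl)-4H-1,3-dioxin-4-one
Product: 8 7-hydroxy-2,2-dimethyl-5-tridecyl-4H-1,3-benzodioxin-4-one, via racemic cyclic aldol 7 (not isolated)
Conditions: Et3N (2 equiv), CH2Cl2, 0 °C → rt; then CF3CO2H, rt
Reagents that add atoms: none
Why: Et3N removes a proton from the side-chain methylene between the dioxinone and the first ketone, giving an extended dienolate whose charge is shared by the dioxinone α-carbon, the future ring C6. That carbon adds to the tridecyl ketone carbon, the future ring C1, in an intramolecular aldol reaction that forms C1–C6 and gives the cyclic β-hydroxy ketone 7; the closure is 6-(enolexo)-exo-trig, a favoured mode for enolates. Base-induced β-elimination of the tertiary hydroxyl across C1–C2 and enolisation of the C3 ketone then give the arene, and the acid treatment dehydrates any aldol that remains. The closest known reaction type is the biomimetic aldol aromatisation of 6-(2,4-dioxoalkyl)dioxinones, masked 3,5,7-triketo acids, to resorcylate acetonides. No stereocentre survives, because the carbinol carbon of 7 becomes sp2. The step needs C-aldol closure and neither Claisen closure nor O-cyclisation: the carboxyl carbon is held in the heterocycle trans to the side chain across the ring double bond and is deactivated as a vinylogous carbonate, so no chain carbanion can reach it, and the nearer ketone could only give a four-membered ring. O-Cyclisation to a 4-pyranone is favoured by acid activation of the dioxinone, which is why base is applied first and acid only after the carbocycle has formed. The product has C3–OH free and the C5 oxygen inside the acetonide, which is the differentiation used in the following steps.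

Step 5
Reactants: 8 7-hydroxy-2,2-dimethyl-5-tridecyl-4H-1,3-benzodioxin-4-one
Product: 9 7-(benzyloxy)-2,2-dimethyl-5-tridecyl-4H-1,3-benzodioxin-4-one
Conditions: BnBr, K2CO3, DMF, rt
Reagents that add atoms: benzyl bromide, BrCc1ccccc1
Why: Williamson etherification of the only free phenol; the C5 oxygen is masked in the acetonide, and K2CO3 in an aprotic solvent leaves the benzodioxinone intact.

Step 6
Reactants: 9 7-(benzyloxy)-2,2-dimethyl-5-tridecyl-4H-1,3-benzodioxin-4-one
Product: 10 4-(benzyloxy)-2-hydroxy-N-methoxy-N-methyl-6-tridecylbenzamide
Conditions: MeNHOMe·HCl, iPrMgCl, THF, −20 °C → rt; aq. NH4Cl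
Reagents that add atoms: N,O-dimethylhydroxylamine hydrochloride, CNOC.Cl
Why: The chloromagnesium amide of N,O-dimethylhydroxylamine attacks the activated aryl ester carbonyl of the benzodioxinone (Weinreb aminolysis of an ester); collapse of the adduct opens the heterocycle, releases the acetonide carbon as acetone and frees the C5 phenol. The fused ring holds the carbonyl in the arene plane, so its faces stay accessible despite the ortho chain.

Step 7
Reactants: 10 4-(benzyloxy)-2-hydroxy-N-methoxy-N-methyl-6-tridecylbenzamide
Product: 11 1-[4-(benzyloxy)-2-hydroxy-6-tridecylphenyl]ethan-1-one
Conditions: MeMgBr (4 equiv), THF, 0 °C → rt; aq. NH4Cl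
Reagents that add atoms: methylmagnesium bromide, C[Mg]Br
Why: The first equivalent of MeMgBr forms the bromomagnesium phenoxide and further reagent adds once to the amide (Weinreb ketone synthesis). The N-methoxy chelate keeps the tetrahedral adduct until work-up, so no tertiary alcohol should form.

Step 8
Reactants: 11 1-[4-(benzyloxy)-2-hydroxy-6-tridecylphenyl]ethan-1-one
Product: 12 1-[4-(benzyloxy)-2-methoxy-6-tridecylphenyl]ethan-1-one
Conditions: MeI, K2CO3, DMF, 40 °C
Reagents that add atoms: iodomethane, CI
Why: Williamson methylation of the C5 phenol; K2CO3 is too weak to enolise the ketone, so only O-methylation is expected, and gentle warming overcomes the hydrogen bond to the ortho carbonyl.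

Step 9
Reactants: 12 1-[4-(benzyloxy)-2-methoxy-6-tridecylphenyl]ethan-1-one
Product: 13 4-(benzyloxy)-2-methoxy-6-tridecylphenyl acetate
Conditions: mCPBA, CF3CO2H (cat.), CH2Cl2, 0 °C → rt
Reagents that add atoms: 3-chloroperbenzoic acid (mCPBA), OOC(=O)c1cccc(Cl)c1
Why: Baeyer–Villiger oxidation; the peracid adds to the ketone and the electron-rich 2,4-dialkoxy-6-alkylphenyl group migrates in preference to methyl, inserting oxygen into the C6–acyl bond and giving the aryl acetate of the target directly. Migration is helped by the ortho and para oxygen donors and by relief of strain at the twisted ketone.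

Step 10
Reactants: 13 4-(benzyloxy)-2-methoxy-6-tridecylphenyl acetate
Product: 14 ardisiphenol D (4-hydroxy-2-methoxy-6-tridecylphenyl acetate)
Conditions: H2 (1 atm), Pd/C (10% Pd on carbon), EtOAc, rt
Reagents that add atoms: none
Why: Hydrogenolysis of the benzyl ether in a neutral, non-nucleophilic solvent; the aryl acetate, the methyl ether and the arene are inert under these conditions, so solvolysis or acyl transfer is not expected.

## Compound list

1 | tetradecanoyl chloride | CCCCCCCCCCCCCC(Cl)=O | starting material
2 | N-methoxy-N-methyltetradecanamide | CCCCCCCCCCCCCC(=O)N(C)OC | intermediate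
3 | 2,2,6-trimethyl-4H-1,3-dioxin-4-one | CC1=CC(=O)OC(C)(C)O1 | starting material
4 | acetyl chloride | CC(Cl)=O | starting material
5 | 2,2-dimethyl-6-(2-oxopropyl)-4H-1,3-dioxin-4-one | CC(=O)CC1=CC(=O)OC(C)(C)O1 | intermediate
6 | 2,2-dimethyl-6-(2,4-dioxoheptadecyl)-4H-1,3-dioxin-4-one | CCCCCCCCCCCCCC(=O)CC(=O)CC1=CC(=O)OC(C)(C)O1 | intermediate
7 | 5-hydroxy-2,2-dimethyl-5-tridecyl-5,6-dihydro-4H-1,3-benzodioxine-4,7(8H)-dione (racemic; formed and consumed in step 4) | CCCCCCCCCCCCCC1(O)CC(=O)CC2=C1C(=O)OC(C)(C)O2 | intermediate
8 | 7-hydroxy-2,2-dimethyl-5-tridecyl-4H-1,3-benzodioxin-4-one | CCCCCCCCCCCCCc1cc(O)cc2OC(C)(C)OC(=O)c12 | intermediate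
9 | 7-(benzyloxy)-2,2-dimethyl-5-tridecyl-4H-1,3-benzodioxin-4-one | CCCCCCCCCCCCCc1cc(OCc3ccccc3)cc2OC(C)(C)OC(=O)c12 | intermediate
10 | 4-(benzyloxy)-2-hydroxy-N-methoxy-N-methyl-6-tridecylbenzamide | CCCCCCCCCCCCCc1cc(OCc2ccccc2)cc(O)c1C(=O)N(C)OC | intermediate
11 | 1-[4-(benzyloxy)-2-hydroxy-6-tridecylphenyl]ethan-1-one | CCCCCCCCCCCCCc1cc(OCc2ccccc2)cc(O)c1C(C)=O | intermediate
12 | 1-[4-(benzyloxy)-2-methoxy-6-tridecylphenyl]ethan-1-one | CCCCCCCCCCCCCc1cc(OCc2ccccc2)cc(OC)c1C(C)=O | intermediate
13 | 4-(benzyloxy)-2-methoxy-6-tridecylphenyl acetate | CCCCCCCCCCCCCc1cc(OCc2ccccc2)cc(OC)c1OC(C)=O | intermediate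
14 | ardisiphenol D, 4-hydroxy-2-methoxy-6-tridecylphenyl acetate | CCCCCCCCCCCCCc1cc(O)cc(OC)c1OC(C)=O | target

## Step count and risk

Total step count: 10. Longest linear sequence: 9 steps (steps 2 to 10 from 3; equally steps 1 and 3 to 10 from 1).

Least certain steps:

**Step 4 (key step).** The likeliest failure is diversion of the open chain before the carbocycle has formed. An enol oxygen can add to the dioxinone enol-ether carbon with loss of the acetonide, which leads to a 4-pyranone. The aldol 7 may also dehydrate incompletely or revert by retro-aldol cleavage.
Fallback, from 6 to 10: 6 would be heated in toluene with N,O-dimethylhydroxylamine (from its hydrochloride and Et3N). Retro-[4+2] loss of acetone gives the acylketene, which the amine traps as N-methoxy-N-methyl-3,5,7-trioxoicosanamide F1. The same C1–C6 aldol closure would then be run on this open-chain triketo amide with K2CO3 in iPrOH followed by methanolic HCl, giving 2,4-dihydroxy-N-methoxy-N-methyl-6-tridecylbenzamide F2. Benzylation of the unhindered para hydroxyl with one equivalent of BnBr and K2CO3 in acetone would give 10, so that 8 and 9 are bypassed. This fallback depends on the para hydroxyl reacting ahead of the ortho one.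

**Step 3.** The dianion may deprotonate the α-methylene of amide 2 and not add to it, or the second deprotonation of 5 may be incomplete. Either process returns 5.
Fallback, from 5 to 6: the dianion of 5 (LiN(iPr)2, THF, −78 °C) would be added to tetradecanal, a much faster electrophile, to give the racemic aldol 6-(4-hydroxy-2-oxoheptadecyl)-2,2-dimethyl-4H-1,3-dioxin-4-one F3. Oxidation of the secondary alcohol with Dess–Martin periodinane in CH2Cl2 would give 6.

**Step 7.** The amide carbonyl of 10 lies between the C1 chain and the magnesium phenoxide and is twisted out of the ring plane. Addition may stall, and MeMgBr may then act as a base and remove the N-methoxy group as formaldehyde.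
Fallback, from 9 to 11: 9 would be saponified with KOH in aqueous THF to 4-(benzyloxy)-2-hydroxy-6-tridecylbenzoic acid F4, with the acetonide carbon leaving as acetone and acidification kept cold to avoid decarboxylation. The dilithium salt would be treated with excess MeLi in THF at 0 °C and quenched with Me3SiCl and dilute acid, the classical conversion of a lithium carboxylate into a methyl ketone, to give 11. Steps 6 and 7 are replaced.

**Step 9.** Peracid addition to the di-ortho-substituted ketone may be slow. Oxidation of the electron-rich ring could then compete, and the acid formed could cleave the new aryl acetate.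
Fallback, from 10 to 13 (it also bypasses step 7): 10 would be O-methylated (MeI, K2CO3) to 4-(benzyloxy)-N,2-dimethoxy-N-methyl-6-tridecylbenzamide F5. Reduction with iBu2AlH at −78 °C would give 4-(benzyloxy)-2-methoxy-6-tridecylbenzaldehyde F6. The aldehyde would undergo Dakin-type Baeyer–Villiger oxidation with mCPBA, which is far easier for an electron-rich aldehyde than for the ketone, to give 4-(benzyloxy)-2-methoxy-6-tridecylphenyl formate F7. Methanolysis (K2CO3, MeOH) would give 4-(benzyloxy)-2-methoxy-6-tridecylphenol F8, and acetylation with Ac2O, pyridine and DMAP would give 13.

## Further compounds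

F1 | step 4 | N-methoxy-N-methyl-3,5,7-trioxoicosanamide | CCCCCCCCCCCCCC(=O)CC(=O)CC(=O)CC(=O)N(C)OC
F2 | step 4 | 2,4-dihydroxy-N-methoxy-N-methyl-6-tridecylbenzamide | CCCCCCCCCCCCCc1cc(O)cc(O)c1C(=O)N(C)OC
F3 | step 3 | 6-(4-hydroxy-2-oxoheptadecyl)-2,2-dimethyl-4H-1,3-dioxin-4-one (racemic) | CCCCCCCCCCCCCC(O)CC(=O)CC1=CC(=O)OC(C)(C)O1
F4 | step 7 | 4-(benzyloxy)-2-hydroxy-6-tridecylbenzoic acid | CCCCCCCCCCCCCc1cc(OCc2ccccc2)cc(O)c1C(O)=O
F5 | step 9 | 4-(benzyloxy)-N,2-dimethoxy-N-methyl-6-tridecylbenzamide | CCCCCCCCCCCCCc1cc(OCc2ccccc2)cc(OC)c1C(=O)N(C)OC
F6 | step 9 | 4-(benzyloxy)-2-methoxy-6-tridecylbenzaldehyde | CCCCCCCCCCCCCc1cc(OCc2ccccc2)cc(OC)c1C=O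
F7 | step 9 | 4-(benzyloxy)-2-methoxy-6-tridecylphenyl formate | CCCCCCCCCCCCCc1cc(OCc2ccccc2)cc(OC)c1OC=O
F8 | step 9 | 4-(benzyloxy)-2-methoxy-6-tridecylphenol | CCCCCCCCCCCCCc1cc(OCc2ccccc2)cc(OC)c1O
A1 | alternative 1 | 2-methoxy-6-tridecyl-4-(triisopropylsilyloxy)phenol | CCCCCCCCCCCCCc1cc(O[Si](C(C)C)(C(C)C)C(C)C)cc(OC)c1O
A2 | alternative 1 | 1-fluoro-3-methoxy-5-(triisopropylsilyloxy)benzene | COc1cc(F)cc(O[Si](C(C)C)(C(C)C)C(C)C)c1
A3 | alternative 1 | tridecyllithium | [Li]CCCCCCCCCCCCC
A4 | alternative 2 | 1-[4-(tert-butyldimethylsilyloxy)-2-methoxy-6-tridecylphenyl]ethanone | CCCCCCCCCCCCCc1cc(O[Si](C)(C)C(C)(C)C)cc(OC)c1C(C)=O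
A5 | alternative 2 | 1-methoxy-3-(tert-butyldimethylsilyloxy)cyclohexa-1,3-diene | COC1=CC(O[Si](C)(C)C(C)(C)C)=CCC1
A6 | alternative 2 | heptadec-3-yn-2-one | CCCCCCCCCCCCCC#CC(C)=O
A7 | alternative 3 | 2-methoxy-6-tridecylbenzene-1,4-diol | CCCCCCCCCCCCCc1cc(O)cc(OC)c1O
A8 | alternative 3 | 4-hydroxy-3-methoxy-4-(pentadec-1-en-2-yl)cyclobut-2-en-1-one (racemic) | CCCCCCCCCCCCCC(=C)C1(O)C(OC)=CC1=O
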